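**Retrosynthetic overview**

1. Target 24 ← Z-benzylidene lactone 22 by two final deprotections: fluoride for the C7 silyl ether, then BCl3 for the C6 isopropyl ether.
2. Lactone ring (O1–C2–C3 and the benzylidene carbon) ← acyl phenol 18 + phenylpyruvic acid 19: acid-mediated hydroxyalkylation at C3a, lactonisation onto the C7a hydroxyl, dehydration. The C5 ketone is unmasked from dithiane 17 before this acid step.
3. Benzene ring ← cyclobutenone 9 + methoxyacetylene 12 by thermal benzannulation (bonds C3a–C7a, C4–C5, C7–C7a). The structural feature used, in benzofuranone numbering: on the hexasubstituted benzene ring the methoxy-bearing C4 and the O1-bearing C7a are meta, separated only by C3a, while C5 (acyl), C6–O, C7–O and C7a–O are four neighbouring carbons. An ynol ether supplies C3a–C4 and a squarate-derived vinylketene supplies C7a, C5, C6 and C7, so the four oxygens arrive as OH, OMe, OiPr and OTBS and C3a is the only ring C–H.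
4. 9 ← diisopropyl squarate 3 + the lithiated dithiane of 3-phenylpropanal (addition/rearrangement to dione 7, regioselective hydride reduction, silylation); 12 ← chloroacetaldehyde dimethyl acetal 10.
5. Ring order: cyclobutene (purchased) → benzene ring (step 6) → lactone ring (step 8).

Key step: step 6

Remark: the exocyclic alkene of the target is Z (phenyl cis to the lactone carbonyl, as in the SMILES). Compounds 5, 6, 8, 9, 14, 16, 20 and 21 each carry one transient stereocentre and are racemic; this is immaterial because every such centre becomes sp2 later.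

**Route**

Step 1
Reactants: 1 3-phenylpropanal
Product: 2 2-(2-phenylethyl)-1,3-dithiane
Conditions: HS(CH2)3SH, BF3·OEt2 (cat.), CH2Cl2, 0 °C → rt
Reagents that add atoms: propane-1,3-dithiol, SCCCS
Why: Lewis-acid dithioacetalisation of an unhindered aliphatic aldehyde is a standard reaction and raises no selectivity question.

Step 2
Reactants: 2 2-(2-phenylethyl)-1,3-dithiane; 3 diisopropyl squarate
Product: 7 3-isopropoxy-4-[2-(2-phenylethyl)-1,3-dithian-2-yl]cyclobut-3-ene-1,2-dione, via lithiated dithiane 4 (not isolated), via lithium alkoxide adduct 5 (not isolated), via tertiary trifluoroacetate 6 (not isolated)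
Conditions: 2, n-BuLi, THF, −30 °C; add to 3, THF, −78 °C; (CF3CO)2O, −78 °C; then H2O, −78 °C → rt
Reagents that add atoms: water, O
Why: Corey–Seebach umpolung followed by the usual squarate-to-cyclobutenedione rearrangement: the 2-lithiodithiane adds 1,2 to one squarate carbonyl, trifluoroacetylation of the alkoxide lets the ester ionise to the isopropoxy-stabilised cyclobutenyl cation, and water on work-up captures it at the remote alkoxy carbon with loss of isopropanol, so the charge stays away from the dithiane sulfur atoms.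

Step 3
Reactants: 7 3-isopropoxy-4-[2-(2-phenylethyl)-1,3-dithian-2-yl]cyclobut-3-ene-1,2-dione
Product: 8 4-hydroxy-3-isopropoxy-2-[2-(2-phenylethyl)-1,3-dithian-2-yl]cyclobut-2-en-1-one (racemic)
Conditions: LiAlH(OtBu)3, THF, −78 → −40 °C; aqueous work-up
Reagents that add atoms: none
Why: Chemoselective carbonyl reduction with a mild hydride: the carbonyl next to the isopropoxy-bearing carbon is ketone-like, whereas the other is a vinylogous ester shielded by the dithiane, so hydride adds only to the former; the carbinol centre forms as a racemate and later becomes aromatic C7.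

Step 4
Reactants: 8 4-hydroxy-3-isopropoxy-2-[2-(2-phenylethyl)-1,3-dithian-2-yl]cyclobut-2-en-1-one (racemic)
Product: 9 4-(tert-butyldimethylsilyloxy)-3-isopropoxy-2-[2-(2-phenylethyl)-1,3-dithian-2-yl]cyclobut-2-en-1-one (racemic)
Conditions: TBSCl, imidazole, DMF, 0 °C → rt
Reagents that add atoms: tert-butyldimethylsilyl chloride, CC(C)(C)[Si](C)(C)Cl
Why: Standard imidazole-mediated silylation of a secondary alcohol under mildly basic conditions, which avoids the acid-induced rearrangement of the 4-hydroxycyclobutenone.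

Step 5
Reactants: 10 chloroacetaldehyde dimethyl acetal
Product: 12 methoxyacetylene, via sodium methoxyacetylide 11 (not isolated)
Conditions: NaNH2 (3 equiv), liquid NH3, −33 °C; evaporate NH3; cold sat. aq. NaCl, −20 °C; distil into cold toluene
Reagents that add atoms: none
Why: Double β-elimination (HCl, then methanol) from the chloroacetal with NaNH2 is the classical preparation of 1-alkoxyalkynes; protonation of the acetylide with cold brine liberates the low-boiling ynol ether, which is distilled and used at once.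

Step 6
Reactants: 9 4-(tert-butyldimethylsilyloxy)-3-isopropoxy-2-[2-(2-phenylethyl)-1,3-dithian-2-yl]cyclobut-2-en-1-one (racemic); 12 methoxyacetylene
Product: 17 2-(tert-butyldimethylsilyloxy)-3-isopropoxy-5-methoxy-4-[2-(2-phenylethyl)-1,3-dithian-2-yl]phenol, via silyloxyvinylketene 13 (not isolated), via vinylcyclobutenone adduct 14 (not isolated), via dienylketene 15 (not isolated), via cyclohexadienone 16 (not isolated)
Conditions: 12 (4 equiv), toluene, sealed tube, 80 °C then 110 °C
Reagents that add atoms: none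
Why: This is a Danheiser-type cyclobutenone–ynol ether benzannulation, a known thermal cascade of four pericyclic events. A 4π electrocyclic opening of 9 with the silyloxy group rotating outward gives vinylketene 13, and a (2+2) cycloaddition with methoxyacetylene gives 4-vinylcyclobutenone 14 (new bonds C3a–C7a and C4–C5). Reversible 4π opening of 14 gives dienylketene 15, and since only the isomer with the ketene arm and the silyloxyvinyl arm cis can close, the equilibrium drains through it. The benzene ring is closed by a thermal 6π electrocyclisation that joins the ketene carbon (C7a) to the silyloxy-bearing terminus (C7), and cyclohexadienone 16 tautomerises to phenol 17, so no stereocentre survives and the racemic centre of 9 is erased. The one selectivity required is the orientation of the alkyne, and it is fixed by polarity: the unsubstituted carbon of the ynol ether is its nucleophilic end and bonds to the electrophilic ketene carbon, which places OMe meta to the new OH and next to the dithiane-bearing C5. The ketene α-carbon carries a tertiary substituent, but tert-alkyl ketenes are known to undergo (2+2) additions with electron-rich alkynes, and the neutral conditions leave the dithiane, the isopropyl ether and the silyl ether untouched.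

Step 7
Reactants: 17 2-(tert-butyldimethylsilyloxy)-3-isopropoxy-5-methoxy-4-[2-(2-phenylethyl)-1,3-dithian-2-yl]phenol
Product: 18 1-[3-(tert-butyldimethylsilyloxy)-4-hydroxy-2-isopropoxy-6-methoxyphenyl]-3-phenylpropan-1-one
Conditions: MeI, CaCO3, MeCN/H2O (4:1), 45 °C
Reagents that add atoms: water, O
Why: Alkylative dithiane hydrolysis (S-methylation, opening to an aryl-stabilised thionium ion, capture by water) is neither oxidative nor acidic, so the free phenol, the silyl ether and the unsubstituted C3a are spared; it is placed before the acid step because a dithianyl group on this trioxygenated ring would be prone to ipso-protonation and loss as a dithienium ion.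

Step 8
Reactants: 18 1-[3-(tert-butyldimethylsilyloxy)-4-hydroxy-2-isopropoxy-6-methoxyphenyl]-3-phenylpropan-1-one; 19 phenylpyruvic acid
Product: 22 (3Z)-3-benzylidene-7-(tert-butyldimethylsilyloxy)-6-isopropoxy-4-methoxy-5-(3-phenylpropanoyl)-1-benzofuran-2(3H)-one, via hydroxy acid 20 (not isolated), via hydroxy lactone 21 (not isolated)
Conditions: 19 (2 equiv), CF3CO2H/CH2Cl2 (1:1), rt → 40 °C
Reagents that add atoms: none
Why: Tandem Friedel–Crafts hydroxyalkylation/lactonisation/dehydration of a phenol with an α-keto acid: the only free ring position, C3a (ortho to the C7a hydroxyl and the C4 methoxy group, para to the C6 isopropoxy group), attacks the protonated ketone, the C7a hydroxyl closes the five-membered lactone, and acid-promoted loss of water gives the benzylidene lactone, which should settle under these equilibrating conditions as the Z isomer because the E isomer would press the phenyl ring against the C4 methoxy group.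

Step 9
Reactants: 22 (3Z)-3-benzylidene-7-(tert-butyldimethylsilyloxy)-6-isopropoxy-4-methoxy-5-(3-phenylpropanoyl)-1-benzofuran-2(3H)-one
Product: 23 (3Z)-3-benzylidene-7-hydroxy-6-isopropoxy-4-methoxy-5-(3-phenylpropanoyl)-1-benzofuran-2(3H)-one
Conditions: HF·pyridine, THF/pyridine, 0 °C → rt
Reagents that add atoms: none
Why: Fluoride-mediated Si–O cleavage under mildly acidic conditions removes the aryl silyl ether without opening the aryl lactone or adding to the benzylidene acceptor.

Step 10
Reactants: 23 (3Z)-3-benzylidene-7-hydroxy-6-isopropoxy-4-methoxy-5-(3-phenylpropanoyl)-1-benzofuran-2(3H)-one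
Product: 24 (3Z)-3-benzylidene-6,7-dihydroxy-4-methoxy-5-(3-phenylpropanoyl)-1-benzofuran-2(3H)-one
Conditions: BCl3 (3 equiv), CH2Cl2, −78 → −20 °C; then H2O
Reagents that add atoms: none
Why: Lewis-acid ether cleavage: BCl3 dealkylates a secondary (isopropyl) aryl ether much faster than a methyl aryl ether, here assisted by the neighbouring C7 borate and the C5 ketone, so the C6 hydroxyl should be freed at low temperature while the C4 methyl ether and the lactone persist.

**Compound list**

1 | 3-phenylpropanal | O=CCCc1ccccc1 | starting material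
2 | 2-(2-phenylethyl)-1,3-dithiane | C1(CCc2ccccc2)SCCCS1 | intermediate
3 | diisopropyl squarate | CC(C)OC1=C(OC(C)C)C(=O)C1=O | starting material
4 | 2-lithio-2-(2-phenylethyl)-1,3-dithiane | [Li]C1(CCc2ccccc2)SCCCS1 | intermediate
5 | lithium alkoxide of 4-hydroxy-2,3-diisopropoxy-4-[2-(2-phenylethyl)-1,3-dithian-2-yl]cyclobut-2-en-1-one (racemic) | CC(C)OC1=C(OC(C)C)C([O-])(C2(CCc3ccccc3)SCCCS2)C1=O.[Li+] | intermediate
6 | 2,3-diisopropoxy-4-oxo-1-[2-(2-phenylethyl)-1,3-dithian-2-yl]cyclobut-2-en-1-yl trifluoroacetate (racemic) | CC(C)OC1=C(OC(C)C)C(OC(=O)C(F)(F)F)(C2(CCc3ccccc3)SCCCS2)C1=O | intermediate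
7 | 3-isopropoxy-4-[2-(2-phenylethyl)-1,3-dithian-2-yl]cyclobut-3-ene-1,2-dione | CC(C)OC1=C(C2(CCc3ccccc3)SCCCS2)C(=O)C1=O | intermediate
8 | 4-hydroxy-3-isopropoxy-2-[2-(2-phenylethyl)-1,3-dithian-2-yl]cyclobut-2-en-1-one (racemic) | CC(C)OC1=C(C2(CCc3ccccc3)SCCCS2)C(=O)C1O | intermediate
9 | 4-(tert-butyldimethylsilyloxy)-3-isopropoxy-2-[2-(2-phenylethyl)-1,3-dithian-2-yl]cyclobut-2-en-1-one (racemic) | CC(C)OC1=C(C2(CCc3ccccc3)SCCCS2)C(=O)C1O[Si](C)(C)C(C)(C)C | intermediate
10 | chloroacetaldehyde dimethyl acetal | COC(CCl)OC | starting material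
11 | sodium methoxyacetylide | COC#C[Na] | intermediate
12 | methoxyacetylene | COC#C | intermediate
13 | 4-(tert-butyldimethylsilyloxy)-3-isopropoxy-2-[2-(2-phenylethyl)-1,3-dithian-2-yl]buta-1,3-dien-1-one (vinylketene, silyloxy group trans to the ketene-bearing carbon) | O=C=C(C1(CCc2ccccc2)SCCCS1)/C(OC(C)C)=C/O[Si](C)(C)C(C)(C)C | intermediate
14 | 4-[2-(tert-butyldimethylsilyloxy)-1-isopropoxyvinyl]-3-methoxy-4-[2-(2-phenylethyl)-1,3-dithian-2-yl]cyclobut-2-en-1-one (racemic) | O=C1C=C(OC)C1(C2(CCc3ccccc3)SCCCS2)/C(OC(C)C)=C/O[Si](C)(C)C(C)(C)C | intermediate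
15 | 6-(tert-butyldimethylsilyloxy)-5-isopropoxy-3-methoxy-4-[2-(2-phenylethyl)-1,3-dithian-2-yl]hexa-1,3,5-trien-1-one (dienylketene, ketene arm and silyloxyvinyl arm cis) | O=C=C/C(OC)=C(\C(OC(C)C)=C\O[Si](C)(C)C(C)(C)C)C1(CCc2ccccc2)SCCCS1 | intermediate
16 | 6-(tert-butyldimethylsilyloxy)-5-isopropoxy-3-methoxy-4-[2-(2-phenylethyl)-1,3-dithian-2-yl]cyclohexa-2,4-dien-1-one (racemic) | O=C1C=C(OC)C(C2(CCc3ccccc3)SCCCS2)=C(OC(C)C)C1O[Si](C)(C)C(C)(C)C | intermediate
17 | 2-(tert-butyldimethylsilyloxy)-3-isopropoxy-5-methoxy-4-[2-(2-phenylethyl)-1,3-dithian-2-yl]phenol | COc1cc(O)c(O[Si](C)(C)C(C)(C)C)c(OC(C)C)c1C1(CCc2ccccc2)SCCCS1 | intermediate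
18 | 1-[3-(tert-butyldimethylsilyloxy)-4-hydroxy-2-isopropoxy-6-methoxyphenyl]-3-phenylpropan-1-one | COc1cc(O)c(O[Si](C)(C)C(C)(C)C)c(OC(C)C)c1C(=O)CCc1ccccc1 | intermediate
19 | phenylpyruvic acid | O=C(O)C(=O)Cc1ccccc1 | starting material
20 | 2-[3-(tert-butyldimethylsilyloxy)-2-hydroxy-4-isopropoxy-6-methoxy-5-(3-phenylpropanoyl)phenyl]-2-hydroxy-3-phenylpropanoic acid (racemic) | COc1c(C(=O)CCc2ccccc2)c(OC(C)C)c(O[Si](C)(C)C(C)(C)C)c(O)c1C(O)(Cc1ccccc1)C(=O)O | intermediate
21 | 3-benzyl-7-(tert-butyldimethylsilyloxy)-3-hydroxy-6-isopropoxy-4-methoxy-5-(3-phenylpropanoyl)-1-benzofuran-2(3H)-one (racemic) | COc1c(C(=O)CCc2ccccc2)c(OC(C)C)c(O[Si](C)(C)C(C)(C)C)c2OC(=O)C(O)(Cc3ccccc3)c12 | intermediate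
22 | (3Z)-3-benzylidene-7-(tert-butyldimethylsilyloxy)-6-isopropoxy-4-methoxy-5-(3-phenylpropanoyl)-1-benzofuran-2(3H)-one | COc1c(C(=O)CCc2ccccc2)c(OC(C)C)c(O[Si](C)(C)C(C)(C)C)c2c1/C(=C/c1ccccc1)C(=O)O2 | intermediate
23 | (3Z)-3-benzylidene-7-hydroxy-6-isopropoxy-4-methoxy-5-(3-phenylpropanoyl)-1-benzofuran-2(3H)-one | COc1c(C(=O)CCc2ccccc2)c(OC(C)C)c(O)c2c1/C(=C/c1ccccc1)C(=O)O2 | intermediate
24 | (3Z)-3-benzylidene-6,7-dihydroxy-4-methoxy-5-(3-phenylpropanoyl)-1-benzofuran-2(3H)-one | COc1c(C(=O)CCc2ccccc2)c(O)c(O)c2c1/C(=C/c1ccccc1)C(=O)O2 | target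

**Step count and risk**

Total step count: 10. Longest linear sequence: 9 steps (steps 1–4 and 6–10, from 3-phenylpropanal); step 5 is a one-step side branch.

Steps most likely to fail:

1. Step 6 (benzannulation). The bimolecular (2+2) capture of the hindered vinylketene may be slower than thermal oligomerisation of the volatile ynol ether, or than O-acylation of the product phenol by uncaptured ketene.
Fallback, from 7 back to 17: replace the bimolecular capture by the intramolecular Moore-type ring expansion of a 4-alkenylcyclobutenone. 1-(Methoxymethoxy)vinyllithium (methoxymethyl vinyl ether, s-BuLi, THF, −78 °C) is added to the ketone-like carbonyl of 7 to give 4-hydroxy-3-isopropoxy-4-[1-(methoxymethoxy)vinyl]-2-[2-(2-phenylethyl)-1,3-dithian-2-yl]cyclobut-2-en-1-one F1. Silylation (TBSOTf, 2,6-lutidine, CH2Cl2, −78 °C) gives its silyl ether F2. Heating in toluene at 110 °C opens the ring with the silyloxy group outward and the vinyl group inward; 6π closure of the dienylketene and tautomerisation give 4-(tert-butyldimethylsilyloxy)-3-isopropoxy-5-(methoxymethoxy)-2-[2-(2-phenylethyl)-1,3-dithian-2-yl]phenol F3, whose free hydroxyl is the future C4 oxygen. O-Methylation (MeI, K2CO3, acetone) gives 1-(tert-butyldimethylsilyloxy)-2-isopropoxy-4-methoxy-6-(methoxymethoxy)-3-[2-(2-phenylethyl)-1,3-dithian-2-yl]benzene F4. Non-acidic removal of the aryl methoxymethyl ether (TMSOTf, 2,2'-bipyridyl, CH2Cl2, then H2O) returns phenol 17.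

2. Step 8 (lactone annulation). Attack of the ketone electrophile at the doubly flanked C3a of the acyl-bearing ring may be slow, the cascade may stall at the hydroxy lactone, or the silyl ether may be partly lost (which would only anticipate step 9).
Fallback, from 18 back to 22: build the lactone first and add the benzylidene carbon afterwards. Glyoxylic acid monohydrate in CF3CO2H/CH2Cl2 hydroxyalkylates C3a (an aldehyde is far less demanding than a ketone) and lactonises to 7-(tert-butyldimethylsilyloxy)-3-hydroxy-6-isopropoxy-4-methoxy-5-(3-phenylpropanoyl)-1-benzofuran-2(3H)-one F5. Hydrogenolysis of the doubly activated benzylic C–O bond (H2, Pd/C, AcOH) gives 7-(tert-butyldimethylsilyloxy)-6-isopropoxy-4-methoxy-5-(3-phenylpropanoyl)-1-benzofuran-2(3H)-one F6. Knoevenagel-type condensation with benzaldehyde (piperidine cat., toluene, 80 °C) gives 22, the Z isomer being favoured thermodynamically for the same steric reason.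

3. Step 7 (dithiane hydrolysis). Competing O-methylation of the free phenol, or stalling at the S-methylsulfonium stage at the congested di-ortho-substituted carbon.
Fallback, from 17 back to 23: cap the phenol and unmask oxidatively. Silylation of 17 (TBSCl, imidazole, DMF) gives 1,2-bis(tert-butyldimethylsilyloxy)-3-isopropoxy-5-methoxy-4-[2-(2-phenylethyl)-1,3-dithian-2-yl]benzene F7. Oxidative dithiane cleavage with PhI(OCOCF3)2 in MeCN/H2O at 0 °C, with no free phenol present, gives 1-[3,4-bis(tert-butyldimethylsilyloxy)-2-isopropoxy-6-methoxyphenyl]-3-phenylpropan-1-one F8. HF·pyridine removes both silyl groups to give 1-(3,4-dihydroxy-2-isopropoxy-6-methoxyphenyl)-3-phenylpropan-1-one F9. The phenylpyruvic acid annulation of step 8 applied to F9 can close only the five-membered lactone onto the C7a oxygen and gives 23 directly.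

**Further compounds**

F1 | step 6 | 4-hydroxy-3-isopropoxy-4-[1-(methoxymethoxy)vinyl]-2-[2-(2-phenylethyl)-1,3-dithian-2-yl]cyclobut-2-en-1-one (racemic) | CC(C)OC1=C(C2(CCc3ccccc3)SCCCS2)C(=O)C1(O)C(=C)OCOC
F2 | step 6 | 4-(tert-butyldimethylsilyloxy)-3-isopropoxy-4-[1-(methoxymethoxy)vinyl]-2-[2-(2-phenylethyl)-1,3-dithian-2-yl]cyclobut-2-en-1-one (racemic) | CC(C)OC1=C(C2(CCc3ccccc3)SCCCS2)C(=O)C1(O[Si](C)(C)C(C)(C)C)C(=C)OCOC
F3 | step 6 | 4-(tert-butyldimethylsilyloxy)-3-isopropoxy-5-(methoxymethoxy)-2-[2-(2-phenylethyl)-1,3-dithian-2-yl]phenol | Oc1cc(OCOC)c(O[Si](C)(C)C(C)(C)C)c(OC(C)C)c1C1(CCc2ccccc2)SCCCS1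
F4 | step 6 | 1-(tert-butyldimethylsilyloxy)-2-isopropoxy-4-methoxy-6-(methoxymethoxy)-3-[2-(2-phenylethyl)-1,3-dithian-2-yl]benzene | COc1cc(OCOC)c(O[Si](C)(C)C(C)(C)C)c(OC(C)C)c1C1(CCc2ccccc2)SCCCS1
F5 | step 8 | 7-(tert-butyldimethylsilyloxy)-3-hydroxy-6-isopropoxy-4-methoxy-5-(3-phenylpropanoyl)-1-benzofuran-2(3H)-one (racemic) | COc1c(C(=O)CCc2ccccc2)c(OC(C)C)c(O[Si](C)(C)C(C)(C)C)c2OC(=O)C(O)c12
F6 | step 8 | 7-(tert-butyldimethylsilyloxy)-6-isopropoxy-4-methoxy-5-(3-phenylpropanoyl)-1-benzofuran-2(3H)-one | COc1c(C(=O)CCc2ccccc2)c(OC(C)C)c(O[Si](C)(C)C(C)(C)C)c2OC(=O)Cc12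
F7 | step 7 | 1,2-bis(tert-butyldimethylsilyloxy)-3-isopropoxy-5-methoxy-4-[2-(2-phenylethyl)-1,3-dithian-2-yl]benzene | COc1cc(O[Si](C)(C)C(C)(C)C)c(O[Si](C)(C)C(C)(C)C)c(OC(C)C)c1C1(CCc2ccccc2)SCCCS1
F8 | step 7 | 1-[3,4-bis(tert-butyldimethylsilyloxy)-2-isopropoxy-6-methoxyphenyl]-3-phenylpropan-1-one | COc1cc(O[Si](C)(C)C(C)(C)C)c(O[Si](C)(C)C(C)(C)C)c(OC(C)C)c1C(=O)CCc1ccccc1
F9 | step 7 | 1-(3,4-dihydroxy-2-isopropoxy-6-methoxyphenyl)-3-phenylpropan-1-one | COc1cc(O)c(O)c(OC(C)C)c1C(=O)CCc1ccccc1
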